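By the reactions listed, the sum [second nucleophile] + [other capture product] + [over-reaction product] stays at the charge of second nucleophile, so in the flask, charged with less second nucleophile than starting material, second nucleophile is the limiting reagent of this branch and bounds other capture product. Second nucleophile charged over starting material charged is the capture ceiling, 50.0 % in the flask.

| flask | starting material | first nucleophile | second nucleophile | remark | time |
|---|---|---|---|---|---|
| gamma | 0.050 M | 0.50 M | 0.050 M | run made earlier |  |
| zeta | 0.20 M | 0.50 M | 0.050 M | run made earlier |  |
| alpha | 0.10 M | 0.50 M | 0.10 M | run made earlier |  |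
| flask | 0.10 M | 0.500 M | 0.0500 M |  | 8.0 min |

| run | time / min | other capture product / % | target / % | starting material / % |
|---|---|---|---|---|
| gamma | 1.50 | 78.3 | 1.4 | 7.1 |
| gamma | 3.00 | 85.0 | 2.0 | 0.9 |
| gamma | 5.00 | 80.0 | 1.8 | 0.5 |
| gamma | 6.00 | 82.3 | 4.6 | 0.1 |
| zeta | 0.833 | 24.2 | 25.4 | 24.0 |
| zeta | 2.50 | 24.3 | 19.2 | 3.1 |
| zeta | 4.00 | 22.4 | 18.5 | 0 |
| zeta | 6.00 | 23.1 | 16.8 | 2.2 |
| alpha | 1.50 | 83.5 | 0 | 9.1 |
| alpha | 3.00 | 88.4 | 0.3 | 2.3 |
| alpha | 5.00 | 88.9 | 2.7 | 0 |
| alpha | 6.00 | 90.3 | 1.1 | 0.6 |

(standard deviation of a reading: 1 percentage point)

- ratio of other capture product to target at 0.40 s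
- ratio of other capture product to target at 8.0 min
- which of other capture product and target there is more of at 8.0 min

- reactions considered so far: starting material -> intermediate; first nucleophile + intermediate -> target; second nucleophile + intermediate -> other capture product; target <-> isomer of the product; first nucleophile <-> dormant form; second nucleophile + target -> over-reaction product

The zeta run has a ceiling of 25.0 % and late readings of 22.4 % and 23.1 %. Of the charge outside other capture product, those late zeta readings show target as 22.8 %. In the flask this reckoning therefore puts target near 11.4 % and the late ratio at 4.38.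

The weak link is whether the flask reaches its ceiling. The gamma run has a ceiling of 100 %, yet other capture product stops near 82.4 %. Integrating the competition over those gamma readings gives a selectivity factor, as a reading, of 198 M⁻¹ times [second nucleophile], hence a reckoned early ratio of 9.90 in the flask. At 0.500 M of first nucleophile, each tenfold fall of [second nucleophile] costs, in this reckoning, 0.0116 M of starting material diverted from capture. The flask is charged with 0.0500 M more starting material than second nucleophile, more than that cost and worth 4.30 powers of ten, so this reckoning puts other capture product at the ceiling.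

The forecast gave 10 early, 4.2 late and other capture product ahead, holding that “second nucleophile runs out”. The late ratio reckoned here, 4.38, stands above the forecast's.

The flask gives 9.90 at 0.40 s and 3.93 at 8.0 min, with other capture product ahead at 46.8 % against 11.9 % of target.

    starting material → intermediate (k = 0.0280 s⁻¹)
    first nucleophile + intermediate → target (k = 65.0 M⁻¹ s⁻¹)
    second nucleophile + intermediate → other capture product (k = 6200 M⁻¹ s⁻¹)
    target ⇌ isomer of the product (K = 3.20, k = 0.0470 s⁻¹)
    first nucleophile ⇌ dormant form (K = 0.390, k = 0.0240 s⁻¹)
    second nucleophile + target → over-reaction product (k = 3.40 M⁻¹ s⁻¹)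

In the flask at 8.0 min, other capture product stands below the ceiling, and with over-reaction product (3.18 %) it makes 50.0 %, the ceiling of 50.0 %. For the neighbour charged with 0.020 M of second nucleophile, the same reckoning gives a ceiling of 20.0 %, target near 18.3 % and a ratio of 1.09. That neighbour ends with 19.0 % of other capture product, 19.0 % of target, a ratio of 0.999, and 61.0 % of isomer of the product.

The runs are simulated for an exercise, and the scatter is random.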